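**Retrosynthetic overview**

1. Target 14 comes from its heptabenzyl ether 13 by neutral hydrogenolysis as the last step.
2. Upper pyranone ring (formed second): the ring O–C8a bond by SNAr of the syn-aldol 11, which keeps the C2–O bond, so syn becomes 2,3-cis; C2–C3 by a reagent-controlled syn-aldol of benzyl aryl ketone 9 with aldehyde 10.
3. C3 (upper unit)–C8 (lower unit): palladium-catalysed α-arylation of enol silane 8 with 8-bromoflavanone 7.
4. Lower pyranone ring (formed first, key step): enol silane 4 and aldehyde 5 in one flask, asymmetric Mukaiyama aldol (C3–C2) then oxa-SNAr (ring O–C8a). The enabling feature is that C8a of the lower phloroglucinol ring is ortho to the C4 carbonyl and meta to both O5 and O7, so a fluorine there is the one SNAr-active position and the ring oxygen can be the former aldehyde oxygen.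
5. Both fluoro ketones (2 and 3) come from one compound, 2',4',6'-trifluoroacetophenone 1; the aromatic rings are bought, not built.

Key step: step 4

Remark: the target as drawn is (2S) in the lower unit and (2R,3R), that is 2,3-cis, in the upper unit. The cis ketone is the less stable C3 epimer and flavanones open under base, so no step after step 4 uses stoichiometric Brønsted base. Slow rotation about the C3–C8 bond gives rotamers, not isomers.

**Route**

Step 1
Reactants: 1 2',4',6'-trifluoroacetophenone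
Product: 2 1-[2,4-bis(benzyloxy)-6-fluorophenyl]ethanone
Conditions: BnOH (2.1 equiv), Cs2CO3 (2.5 equiv), DMSO, 20 → 45 °C
Reagents that add atoms: benzyl alcohol OCc1ccccc1
Why: Twofold SNAr on a ketone-activated trifluoroarene: in a dipolar aprotic solvent with a large cation the para fluorine is replaced first, the second benzyloxide can then only take an ortho fluorine, and the last fluorine stays because the two alkoxy donors have turned the ketone into a vinylogous ester and the alcohol is limited to two equivalents.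

Step 2
Reactants: 2 1-[2,4-bis(benzyloxy)-6-fluorophenyl]ethanone
Product: 3 1-[4,6-bis(benzyloxy)-3-bromo-2-fluorophenyl]ethanone
Conditions: NBS (1.05 equiv), MeCN, 0 → 20 °C, dark
Reagents that add atoms: N-bromosuccinimide O=C1CCC(=O)N1Br
Why: Electrophilic aromatic bromination should go para to the 2-benzyloxy and ortho to the 4-benzyloxy group (the C5 position of 2,4-dialkoxyacetophenones), the site between the two ethers being more crowded, which places bromine on the carbon that becomes C8 of the lower unit.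

Step 3
Reactants: 3 1-[4,6-bis(benzyloxy)-3-bromo-2-fluorophenyl]ethanone
Product: 4 {[1-(4,6-bis(benzyloxy)-3-bromo-2-fluorophenyl)ethenyl]oxy}trimethylsilane
Conditions: TMSOTf (1.2 equiv), Et3N (1.5 equiv), CH2Cl2, 0 °C; pentane, filtration, concentration
Reagents that add atoms: trimethylsilyl triflate C[Si](C)(C)OS(=O)(=O)C(F)(F)F
Why: Soft enolisation and O-silylation of an aryl methyl ketone with a silyl triflate and a tertiary amine, where only one enolisable position exists.

Step 4
Reactants: 4 {[1-(4,6-bis(benzyloxy)-3-bromo-2-fluorophenyl)ethenyl]oxy}trimethylsilane (1.0 equiv); 5 4-(benzyloxy)benzaldehyde (1.2 equiv)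
Product: 7 (2S)-5,7-bis(benzyloxy)-2-[4-(benzyloxy)phenyl]-8-bromo-2,3-dihydro-4H-chromen-4-one, via silyl aldol 6 (not isolated)
Conditions: (R)-N-tosyltryptophan-derived B-butyl-oxazaborolidinone (20 mol %), EtCN, −78 °C; then tetrabutylammonium difluorotriphenylsilicate (TBAT, 30 mol %), −78 → 0 °C
Reagents that add atoms: none
Why: Proposed new method: the chiral boron Lewis acid binds aldehyde 5 (formyl C–H···O contact to the ring oxygen, indole stacked on one face) and the enol silane adds to the exposed Si face with silyl transfer to give 6 (bond C3–C2 of the lower unit); fluoride then removes the silyl group, the unpaired alkoxide attacks the fluorine-bearing carbon ortho to the ketone through a Meisenheimer adduct (bond ring O–C8a), and the fluoride that leaves carries the chain, so the only by-product is Me3SiF. The closest known reactions are the oxazaborolidinone-catalysed Mukaiyama aldol of aryl methyl ketone enol silanes with aldehydes, the racemic aldol/SNAr annulation of ortho-fluoroaryl methyl ketones to chromanones, and the fluoride-catalysed coupling of silyl ethers with aryl fluorides; new is their merger in one flask on this substrate class. The pyranone ring closes by a six-membered intramolecular addition–elimination at an aromatic carbon (6-exo attack on C8a), which leaves the C2–O bond intact, so the (S) centre set in the aldol is carried over with retention. That centre is under catalyst control alone, since neither 4 nor 5 has a stereocentre. The step needs SNAr to outrun retro-aldol and β-elimination of the alkoxide: the acceptor carbon is ortho to the carbonyl, meta to both benzyloxy groups and next to bromine, the nitrile solvent and the ammonium counter-ion leave the alkoxide unpaired, and 4 is the limiting component so that no enol silane is left for an uncatalysed fluoride-triggered aldol.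

Step 5
Reactants: 2 1-[2,4-bis(benzyloxy)-6-fluorophenyl]ethanone
Product: 8 {[1-(2,4-bis(benzyloxy)-6-fluorophenyl)ethenyl]oxy}trimethylsilane
Conditions: TMSOTf (1.2 equiv), Et3N (1.5 equiv), CH2Cl2, 0 °C; pentane, filtration, concentration
Reagents that add atoms: trimethylsilyl triflate C[Si](C)(C)OS(=O)(=O)C(F)(F)F
Why: The same soft enolisation and O-silylation of an aryl methyl ketone as in step 3.

Step 6
Reactants: 7 (2S)-5,7-bis(benzyloxy)-2-[4-(benzyloxy)phenyl]-8-bromo-2,3-dihydro-4H-chromen-4-one; 8 {[1-(2,4-bis(benzyloxy)-6-fluorophenyl)ethenyl]oxy}trimethylsilane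
Product: 9 (2S)-5,7-bis(benzyloxy)-2-[4-(benzyloxy)phenyl]-8-{2-[2,4-bis(benzyloxy)-6-fluorophenyl]-2-oxoethyl}-2,3-dihydro-4H-chromen-4-one
Conditions: Pd2(dba)3 (2.5 mol %), P(t-Bu)3 (6 mol %), Bu3SnF (1.4 equiv), toluene, 85 °C
Reagents that add atoms: none
Why: Palladium-catalysed α-arylation of a methyl ketone silyl enol ether through its tributyltin enolate: the bulky trialkylphosphine drives oxidative addition of the hindered, electron-rich bromide to zerovalent palladium, the medium contains no Brønsted base so the flavanone ring and its C2 centre are left alone, and a second arylation is blocked by the two ortho substituents on each aryl group.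

Step 7
Reactants: 9 (2S)-5,7-bis(benzyloxy)-2-[4-(benzyloxy)phenyl]-8-{2-[2,4-bis(benzyloxy)-6-fluorophenyl]-2-oxoethyl}-2,3-dihydro-4H-chromen-4-one; 10 3,4-bis(benzyloxy)benzaldehyde
Product: 11 (2S)-5,7-bis(benzyloxy)-2-[4-(benzyloxy)phenyl]-8-{(1R,2R)-1-[3,4-bis(benzyloxy)phenyl]-3-[2,4-bis(benzyloxy)-6-fluorophenyl]-1-hydroxy-3-oxopropan-2-yl}-2,3-dihydro-4H-chromen-4-one
Conditions: Ipc2BOTf (1.3 equiv; whichever enantiomer gives the (1R,2R) aldol 11), i-Pr2NEt (1.6 equiv), CH2Cl2, −78 °C; 10 (1.5 equiv), −78 → −20 °C; pH 7 buffer, MeOH, 30% H2O2, 0 °C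
Reagents that add atoms: none
Why: Boron-mediated syn-aldol (Paterson aldol): the benzylic CH2 between ketone and aryl ring is by far the most acidic site, the Z(O)-enol borinate reacts through a Zimmerman–Traxler chair to give the 2,3-syn adduct, and the isopinocampheyl ligands of the chosen series should direct the enolate to the Re face of 10, which sets both new centres, the future C2 and C3 of the upper unit, as R.

Step 8
Reactants: 11 (2S)-5,7-bis(benzyloxy)-2-[4-(benzyloxy)phenyl]-8-{(1R,2R)-1-[3,4-bis(benzyloxy)phenyl]-3-[2,4-bis(benzyloxy)-6-fluorophenyl]-1-hydroxy-3-oxopropan-2-yl}-2,3-dihydro-4H-chromen-4-one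
Product: 13 (2R,3R)-5,7-bis(benzyloxy)-2-[3,4-bis(benzyloxy)phenyl]-3-{(2S)-5,7-bis(benzyloxy)-2-[4-(benzyloxy)phenyl]-4-oxo-3,4-dihydro-2H-chromen-8-yl}-2,3-dihydro-4H-chromen-4-one, via silyl ether 12 (not isolated)
Conditions: TMSCl (1.5 equiv), imidazole (1.5 equiv), CH2Cl2, 0 °C; pentane, filtration, concentration; then TBAT (10 mol %), THF, −40 → 0 °C
Reagents that add atoms: none
Why: Intramolecular SNAr of the secondary alkoxide on the fluorine-bearing carbon ortho to the ketone, run as a fluoride chain from the silyl ether as in step 4: the C–O bond at the carbinol carbon is not touched, so the syn aldol is carried into the 2,3-cis ring with both centres unchanged, and the absence of stoichiometric base protects the epimerisable C3–H and the lower flavanone.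

Step 9
Reactants: 13 (2R,3R)-5,7-bis(benzyloxy)-2-[3,4-bis(benzyloxy)phenyl]-3-{(2S)-5,7-bis(benzyloxy)-2-[4-(benzyloxy)phenyl]-4-oxo-3,4-dihydro-2H-chromen-8-yl}-2,3-dihydro-4H-chromen-4-one
Product: 14 (2R,3R)-2-(3,4-dihydroxyphenyl)-5,7-dihydroxy-3-[(2S)-5,7-dihydroxy-2-(4-hydroxyphenyl)-4-oxo-3,4-dihydro-2H-chromen-8-yl]-2,3-dihydro-4H-chromen-4-one
Conditions: H2 (1 atm), Pd(OH)2/C, EtOAc/MeOH, 20 °C
Reagents that add atoms: none
Why: Hydrogenolysis of the seven benzyl ethers over palladium under neutral conditions, which should touch neither the aryl ketones nor the three stereocentres and avoids the acid or base that would epimerise C3 of the cis ketone.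

**Compound list**

1 | 2',4',6'-trifluoroacetophenone | CC(=O)c1c(F)cc(F)cc1F | starting material
2 | 1-[2,4-bis(benzyloxy)-6-fluorophenyl]ethanone | CC(=O)c1c(F)cc(OCc2ccccc2)cc1OCc1ccccc1 | intermediate
3 | 1-[4,6-bis(benzyloxy)-3-bromo-2-fluorophenyl]ethanone | CC(=O)c1c(F)c(Br)c(OCc2ccccc2)cc1OCc1ccccc1 | intermediate
4 | {[1-(4,6-bis(benzyloxy)-3-bromo-2-fluorophenyl)ethenyl]oxy}trimethylsilane | C=C(O[Si](C)(C)C)c1c(F)c(Br)c(OCc2ccccc2)cc1OCc1ccccc1 | intermediate
5 | 4-(benzyloxy)benzaldehyde | O=Cc1ccc(OCc2ccccc2)cc1 | starting material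
6 | (3S)-1-[4,6-bis(benzyloxy)-3-bromo-2-fluorophenyl]-3-[4-(benzyloxy)phenyl]-3-(trimethylsilyloxy)propan-1-one | O=C(C[C@H](O[Si](C)(C)C)c1ccc(OCc2ccccc2)cc1)c1c(F)c(Br)c(OCc2ccccc2)cc1OCc1ccccc1 | intermediate
7 | (2S)-5,7-bis(benzyloxy)-2-[4-(benzyloxy)phenyl]-8-bromo-2,3-dihydro-4H-chromen-4-one | O=C1C[C@@H](c2ccc(OCc3ccccc3)cc2)Oc2c(Br)c(OCc3ccccc3)cc(OCc3ccccc3)c12 | intermediate
8 | {[1-(2,4-bis(benzyloxy)-6-fluorophenyl)ethenyl]oxy}trimethylsilane | C=C(O[Si](C)(C)C)c1c(F)cc(OCc2ccccc2)cc1OCc1ccccc1 | intermediate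
9 | (2S)-5,7-bis(benzyloxy)-2-[4-(benzyloxy)phenyl]-8-{2-[2,4-bis(benzyloxy)-6-fluorophenyl]-2-oxoethyl}-2,3-dihydro-4H-chromen-4-one | O=C1C[C@@H](c2ccc(OCc3ccccc3)cc2)Oc2c(CC(=O)c3c(F)cc(OCc4ccccc4)cc3OCc3ccccc3)c(OCc3ccccc3)cc(OCc3ccccc3)c12 | intermediate
10 | 3,4-bis(benzyloxy)benzaldehyde | O=Cc1ccc(OCc2ccccc2)c(OCc2ccccc2)c1 | starting material
11 | (2S)-5,7-bis(benzyloxy)-2-[4-(benzyloxy)phenyl]-8-{(1R,2R)-1-[3,4-bis(benzyloxy)phenyl]-3-[2,4-bis(benzyloxy)-6-fluorophenyl]-1-hydroxy-3-oxopropan-2-yl}-2,3-dihydro-4H-chromen-4-one | O=C1C[C@@H](c2ccc(OCc3ccccc3)cc2)Oc2c([C@@H](C(=O)c3c(F)cc(OCc4ccccc4)cc3OCc3ccccc3)[C@@H](O)c3ccc(OCc4ccccc4)c(OCc4ccccc4)c3)c(OCc3ccccc3)cc(OCc3ccccc3)c12 | intermediate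
12 | O-trimethylsilyl ether of 11 at the carbinol oxygen | O=C1C[C@@H](c2ccc(OCc3ccccc3)cc2)Oc2c([C@@H](C(=O)c3c(F)cc(OCc4ccccc4)cc3OCc3ccccc3)[C@@H](O[Si](C)(C)C)c3ccc(OCc4ccccc4)c(OCc4ccccc4)c3)c(OCc3ccccc3)cc(OCc3ccccc3)c12 | intermediate
13 | (2R,3R)-5,7-bis(benzyloxy)-2-[3,4-bis(benzyloxy)phenyl]-3-{(2S)-5,7-bis(benzyloxy)-2-[4-(benzyloxy)phenyl]-4-oxo-3,4-dihydro-2H-chromen-8-yl}-2,3-dihydro-4H-chromen-4-one | O=C1C[C@@H](c2ccc(OCc3ccccc3)cc2)Oc2c1c(OCc1ccccc1)cc(OCc1ccccc1)c2[C@H]1C(=O)c2c(OCc3ccccc3)cc(OCc3ccccc3)cc2O[C@H]1c1ccc(OCc2ccccc2)c(OCc2ccccc2)c1 | intermediate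
14 | (2R,3R)-2-(3,4-dihydroxyphenyl)-5,7-dihydroxy-3-[(2S)-5,7-dihydroxy-2-(4-hydroxyphenyl)-4-oxo-3,4-dihydro-2H-chromen-8-yl]-2,3-dihydro-4H-chromen-4-one | O=C1C[C@@H](c2ccc(O)cc2)Oc2c1c(O)cc(O)c2[C@H]1C(=O)c2c(O)cc(O)cc2O[C@H]1c1ccc(O)c(O)c1 | target

**Step count and risks**

Total steps: 9. Longest linear sequence: 8 (steps 1, 2, 3, 4, 6, 7, 8, 9); step 5 is a one-step branch from 2.

Steps most likely to fail:

1. Step 4 (carries the label). The free alkoxide may undergo retro-aldol or β-elimination faster than it closes the ring, which would erode the enantiomeric purity through uncatalysed re-addition or through chalcone formation. The boron catalyst may also sequester the fluoride and stall the chain, and the sense of induction has to be confirmed on an aliquot quenched before the fluoride stage. The fallback uses known chemistry, sets out from 3 and returns to the route at 7, and forms the ring oxygen–C2 bond instead of the ring oxygen–aryl bond. Hydroxide displaces the activated fluorine of 3 (KOH, DMSO/H2O, 60 °C) to give the phenol 1-[4,6-bis(benzyloxy)-3-bromo-2-hydroxyphenyl]ethanone F1. TMSOTf and Et3N convert it into the bis-silyl compound {[1-(4,6-bis(benzyloxy)-3-bromo-2-(trimethylsilyloxy)phenyl)ethenyl]oxy}trimethylsilane F2. Mukaiyama aldol of F2 with 5 under the (S)-tryptophan-derived oxazaborolidinone (Re-face addition) and dilute HCl work-up should give (3R)-1-[4,6-bis(benzyloxy)-3-bromo-2-hydroxyphenyl]-3-[4-(benzyloxy)phenyl]-3-hydroxypropan-1-one F3. Mitsunobu cyclisation (PPh3, DIAD, THF, 0 °C) then closes the ring with inversion at the carbinol carbon to give 7.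

2. Step 8. The α-aryl aldolate may fragment by retro-aldol before it cyclises, and the cis ketone may epimerise at C3 once formed. The fallback sets out from 11 and returns at 13, and sets C3 by kinetic protonation instead of carrying it from the aldol. Closure under equilibrating conditions (K2CO3, DMF, 20 °C) gives the 2,3-trans epimer (2R,3S)-5,7-bis(benzyloxy)-2-[3,4-bis(benzyloxy)phenyl]-3-{(2S)-5,7-bis(benzyloxy)-2-[4-(benzyloxy)phenyl]-4-oxo-3,4-dihydro-2H-chromen-8-yl}-2,3-dihydro-4H-chromen-4-one F4. TMSOTf and Et3N (CH2Cl2, 40 °C) convert both ketones into the bis(trimethylsilyl enol ether) of F4 F5, in which C3 of the upper unit is trigonal and C2 of the lower unit is untouched. Buffered fluoride (TBAF, AcOH, THF, −78 °C) should protonate C3 from the face opposite the pseudo-axial C2 aryl group and return the cis compound 13.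

3. Step 7. The bulky boron triflate may enolise the doubly ortho-substituted ketone slowly, enolisation at the chromanone CH2 may compete, and facial selectivity may be modest. The fallback sets out from 9 and returns at 11, and replaces the closed boron transition state by a Lewis-acid-catalysed open one. TMSOTf (1.1 equiv) and Et3N silylate the more acidic benzylic position to give the Z-silyl enol ether (2S)-5,7-bis(benzyloxy)-2-[4-(benzyloxy)phenyl]-8-[(Z)-2-[2,4-bis(benzyloxy)-6-fluorophenyl]-2-(trimethylsilyloxy)ethenyl]-2,3-dihydro-4H-chromen-4-one F6. Mukaiyama aldol of F6 with 10 under the (acyloxy)borane catalyst from (2R,3R)-tartaric acid (20 mol %, EtCN, −78 °C) is syn-selective whatever the enol geometry and is expected to expose the Re face; dilute HCl work-up gives 11.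

**Further compounds**

F1 | step 4 | 1-[4,6-bis(benzyloxy)-3-bromo-2-hydroxyphenyl]ethanone | CC(=O)c1c(O)c(Br)c(OCc2ccccc2)cc1OCc1ccccc1
F2 | step 4 | {[1-(4,6-bis(benzyloxy)-3-bromo-2-(trimethylsilyloxy)phenyl)ethenyl]oxy}trimethylsilane | C=C(O[Si](C)(C)C)c1c(O[Si](C)(C)C)c(Br)c(OCc2ccccc2)cc1OCc1ccccc1
F3 | step 4 | (3R)-1-[4,6-bis(benzyloxy)-3-bromo-2-hydroxyphenyl]-3-[4-(benzyloxy)phenyl]-3-hydroxypropan-1-one | O=C(C[C@@H](O)c1ccc(OCc2ccccc2)cc1)c1c(O)c(Br)c(OCc2ccccc2)cc1OCc1ccccc1
F4 | step 8 | (2R,3S)-5,7-bis(benzyloxy)-2-[3,4-bis(benzyloxy)phenyl]-3-{(2S)-5,7-bis(benzyloxy)-2-[4-(benzyloxy)phenyl]-4-oxo-3,4-dihydro-2H-chromen-8-yl}-2,3-dihydro-4H-chromen-4-one | O=C1C[C@@H](c2ccc(OCc3ccccc3)cc2)Oc2c1c(OCc1ccccc1)cc(OCc1ccccc1)c2[C@@H]1C(=O)c2c(OCc3ccccc3)cc(OCc3ccccc3)cc2O[C@H]1c1ccc(OCc2ccccc2)c(OCc2ccccc2)c1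
F5 | step 8 | bis(trimethylsilyl enol ether) of F4 (C3=C4 in both units) | C[Si](C)(C)OC1=C[C@@H](c2ccc(OCc3ccccc3)cc2)Oc2c1c(OCc1ccccc1)cc(OCc1ccccc1)c2C1=C(O[Si](C)(C)C)c2c(OCc3ccccc3)cc(OCc3ccccc3)cc2O[C@H]1c1ccc(OCc2ccccc2)c(OCc2ccccc2)c1
F6 | step 7 | (2S)-5,7-bis(benzyloxy)-2-[4-(benzyloxy)phenyl]-8-[(Z)-2-[2,4-bis(benzyloxy)-6-fluorophenyl]-2-(trimethylsilyloxy)ethenyl]-2,3-dihydro-4H-chromen-4-one | O=C1C[C@@H](c2ccc(OCc3ccccc3)cc2)Oc2c(/C=C(\O[Si](C)(C)C)c3c(F)cc(OCc4ccccc4)cc3OCc3ccccc3)c(OCc3ccccc3)cc(OCc3ccccc3)c12
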